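## Structural features

The target consists of two six-membered rings joined through one sp3 carbon. Ring A is a hexasubstituted benzene in which three hydroxyl groups alternate with a methyl group, a 3-phenylpropanoyl group and the bridging carbon; ring B is the enol form of a 4,4,6,6-tetramethylcyclohexane-1,3,5-trione, bonded through its C2. The bridging carbon is the only stereocentre (S; it carries H, an isobutyl group, ring A and ring B), so no stereocentres stand next to each other and only absolute configuration must be controlled. The molecule is fragile in four ways: the C–C bonds from the stereocentre to the two enol-like rings can ionise (retro-Michael cleavage, which would racemise it); a phenol ortho to the bridge can condense with a ring B carbonyl under acid to a xanthenedione; the trihydroxyarene oxidises readily in basic, aerated media; and the non-enolisable 1,3-dicarbonyl units around the two quaternary carbons are open to retro-Claisen cleavage. The real difficulty is to place six different substituents on ring A beside a stereocentre of one absolute sense without conditions that ionise it, and to build the two quaternary carbons of ring B. The key step exploits the strict O–C–O–C–O–C alternation of ring A: the carbonyl carbon, the methyl-bearing carbon, the alkoxy-bearing carbon and the sp3 carbon of a 3-alkoxy-2-methylcyclobutenone become C–OH, C–CH3, C–O and the carbon attached to the stereocentre, and the two carbons of an oxygenated alkyne become the remaining C–H (later acylated) and C–O. Because the stereocentre is exocyclic to the ring that forms, it can be brought in finished.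

## Logic of the disconnections

30 ⇒ 29. The O–CH2Ph bond on the ring A oxygen between the methyl-bearing and the bridge-bearing carbons is cut. The last step must be neutral because free 30 is sensitive to acid and base. The forward hydrogenolysis must spare the aryl ketone and the enol.

29 ⇒ 26 + 27. Two ring B bonds are cut: the bond from the bridge-bearing ring carbon to one flanking carbonyl carbon (Dieckmann) and the bond from the other flanking carbonyl carbon to its quaternary neighbour (Claisen). Ring B, with both quaternary carbons, then comes from one acyclic keto ester, and the electrophile is a lactone that already holds the stereocentre. The forward step demands C-acylation of a fully substituted enolate and tolerance of an enolisable aryl ketone; the free hydroxyl of 26 is used as its lithium phenoxide, which deactivates that ketone, so no extra protection step is spent.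

26 ⇒ 23 + 24. The aryl–acyl bond and the lactone C–O bond are cut. The only free ring carbon of 23 lies between two hydroxyls, so acylation has one possible site. Only one hydroxyl is ortho to the side chain while the third oxygen is benzylated, so one lactone regioisomer results. The forward step demands a Lewis acid mild enough to keep the benzyl ether.

23 ⇒ 22. The O–Si bond is cut. This frees the second hydroxyl that activates the acylation site. The forward step needs buffered fluoride so that the electron-rich phenoxide is not exposed to air and base.

22 ⇒ 17 + 12 (key). Ring A is cut at the two bonds that join the alkyne carbons to the carbonyl carbon and to the methyl-bearing carbon of 17; the ring closes through the bond between the carbonyl carbon and the former sp3 carbon. All six substituents are set in one neutral thermal step and the stereocentre is a spectator. The forward step demands regiocontrol in the ketene–alkyne union and a ring opening of 17 at a temperature that 12 survives.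

17 ⇒ 15 + 5, then 15 ⇒ 14 ⇒ 13. The two ring bonds of 17 made by a ketene–ynol ether [2+2] are cut; then the acid chloride returns to the half-ester and to the prochiral anhydride 13. The stereocentre thus comes from a catalytic desymmetrisation of a symmetrical, commercial compound. The forward steps demand that the acid chloride is made cold (no ester/acid chloride interchange, which would erode the ee) and that 5 is never heated.

5 ⇒ 1 + 2. The O–C(sp) bond and the C(sp)–CH3 bond are cut. This gives a one-pot assembly from an alcohol, a two-carbon chlorinated unit and a methyl electrophile. The benzyl ynol ether is prone to sigmatropic rearrangement on warming, so it must be used at or below 25 °C; once its oxygen is part of the vinylogous ester 17 this pathway is closed.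

12 ⇒ 10 ⇒ 8 ⇒ 6. The triple bond is traced back to a bromo enol ether (loss of HBr), that to the silyl vinyl ether, and that to the enolate released from 6. The parent silyl ynol ether is not taken as purchasable; this is the classical alkoxyacetylene sequence carried out on a bulky silyl ether. It demands that silicon stays on oxygen throughout, hence the triisopropylsilyl group.

## Other disconnections considered

Alternative 1: The four C–CH3 bonds of ring B are cut, so ring B derives from the 2,4,6-trioxygenated arene of lactone A2. In the forward step an alkoxide in its parent alcohol opens A2 to the ester phenoxide and a methyl halide alkylates each of the two free ring carbons twice, dearomatising the ring to A1 without any ring closure. In its favour: no hindered Claisen bond is needed, the reagents are cheap, and the dearomative tetramethylation of such arenes is the established entry to this trione. On the construction of ring B it is the better of the two plans. Against it: O-methylation and over- or under-alkylation compete, the substituted ring carbon can also be methylated, and the stereocentre sits between a phenoxide and a developing trione under basic conditions. After A1, ring A must still be built from the ester arm, then methylated and acylated regioselectively, which needs more steps than the four that follow the chosen key step. Mechanistically it exchanges a pericyclic, neutral ring A synthesis for ionic polyalkylation; in step economy it is shorter to ring B and longer overall.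

Alternative 2: The same two ring B bonds are cut as in step 11 of the chosen route, but on lactone A4, which already carries the acyl group and two benzyl ethers and would come from a preformed arene. In the forward step the lithium enolate of 27 is C-acylated by A4 and further amide base closes ring B to give A3. In its favour: ring A is bought, not built, and the annulation delivers both quaternary carbons at once. On ring B the two plans are equal, because the chosen route uses this same annulation. Against it: the stereocentre must be set by an enantioselective addition of an isobutyl group to a fully substituted, peri-hindered coumarin or by asymmetric reduction of one, which is less certain than desymmetrising 13; and in A4 the aryl ketone has no neighbouring phenoxide to shield it from enolisation. If that asymmetric step works, Alternative 2 is the better plan in step count; the chosen plan is the safer one in regiochemistry of ring A and in the origin of the stereocentre.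

Alternative 3: The two bonds from the isopropyl carbons to one ring B carbonyl carbon are cut, leaving the acyclic diketone A6 and a one-carbon electrophile. In the forward step excess amide base forms the polyanion of A6 and a dialkyl carbonate acylates both isopropyl carbons in turn, closing ring B to A5. In its favour: A6 is symmetrical, convergent, and open to a catalytic asymmetric conjugate addition at the stereocentre; on convergence it is the equal or the better of the chosen plan. Against it: two tertiary carbanions must each be C-acylated by a weak electrophile to make two quaternary carbons, with O-acylation and mono-acylation as competitors. In addition A5 lacks the acyl group, so a late Friedel–Crafts acylation is needed on a compound that carries ring B, and that is where acid-promoted cyclodehydration to the xanthenedione threatens. The chosen plan forms one hindered C–C bond intermolecularly, closes ring B by a Dieckmann reaction of established type, and installs the acyl group before ring B exists.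

Key step: step 8

Assumption: which pseudoenantiomeric alkaloid ether, (DHQD)2AQN or (DHQ)2AQN, gives 14 and not its enantiomer is settled once by the sign of rotation of the half-ester; both are available.

Remark: the descriptor of the stereocentre changes along the route (S in 14, R in 15 to 28, S in 29 and 30) only because the priority order of its substituents changes; its spatial arrangement is never altered. 17 is used as the mixture of epimers at its ring carbon (one is drawn).

## Steps

Step 1
Reactants: 1 benzyl alcohol; 2 trichloroethene
Product: 5 1-(benzyloxy)prop-1-yne, via benzyl (E)-1,2-dichloroethenyl ether 3 (not isolated), via lithium (benzyloxy)ethynide 4 (not isolated)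
Conditions: KH, THF, 0 °C; 2, −50 °C → rt; n-BuLi (2.4 equiv), −78 → −40 °C; MeI, DMPU, −78 °C → 20 °C; kept below 25 °C
Reagents that add atoms: iodomethane, CI
Why: Trichloroethene route to alkynyl ethers: the alkoxide adds to dichloroethyne formed in situ, n-BuLi removes HCl and exchanges the remaining chlorine for lithium, and the acetylide is C-methylated; no stereocentre is involved.

Step 2
Reactants: 6 tetrahydrofuran
Product: 8 (ethenyloxy)tri(propan-2-yl)silane, via lithium ethenolate 7 (not isolated)
Conditions: n-BuLi, THF, 25 °C, 16 h; then i-Pr3SiOTf, −78 → 0 °C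
Reagents that add atoms: tri(propan-2-yl)silyl trifluoromethanesulfonate, CC(C)[Si](C(C)C)(C(C)C)OS(=O)(=O)C(F)(F)F
Why: α-Lithiation of the cyclic ether and cycloreversion release ethene and the acetaldehyde enolate, which is O-silylated by the hard silyl triflate.

Step 3
Reactants: 8 (ethenyloxy)tri(propan-2-yl)silane
Product: 10 [(Z)-2-bromoethenyloxy]tri(propan-2-yl)silane, via 1,2-dibromoethyl silyl ether 9 (not isolated)
Conditions: Br2, CH2Cl2, −78 °C; then Et3N, −78 °C → rt
Reagents that add atoms: bromine, BrBr
Why: Bromine addition to the enol ether, then amine-promoted loss of HBr through the oxocarbenium ion, as in the classical preparation of 2-bromovinyl ethers; the Z isomer should predominate and either isomer serves.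

Step 4
Reactants: 10 [(Z)-2-bromoethenyloxy]tri(propan-2-yl)silane
Product: 12 (ethynyloxy)tri(propan-2-yl)silane, via lithium siloxyethynide 11 (not isolated)
Conditions: LiN(i-Pr)2 (2.2 equiv), THF, −78 → −20 °C; sat. aq. NH4Cl, −78 °C; distillation
Reagents that add atoms: none
Why: Dehydrobromination of a 2-halovinyl ether to the alkynyl ether (anti-periplanar H and Br in the Z isomer; α-elimination with 1,2-shift leads to the same alkyne); the second equivalent of base holds the product as its acetylide until the quench, and the bulky silyl group stays on oxygen.

Step 5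
Reactants: 13 3-(2-methylpropyl)glutaric anhydride
Product: 14 (3S)-3-(2-methoxy-2-oxoethyl)-5-methylhexanoic acid
Conditions: MeOH (10 equiv), (DHQD)2AQN (10 mol %), Et2O, −30 °C; acid wash recovers the catalyst
Reagents that add atoms: methanol, CO
Why: Cinchona alkaloid-catalysed enantioselective alcoholysis of a prochiral cyclic anhydride: the quinuclidine nitrogen acts as general base and its chiral pocket differentiates the two enantiotopic carbonyl groups, which sets the only stereocentre; the ee can be raised by crystallising a 1-phenylethylammonium salt.

Step 6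
Reactants: 14 (3S)-3-(2-methoxy-2-oxoethyl)-5-methylhexanoic acid
Product: 15 methyl (3R)-3-(2-chloro-2-oxoethyl)-5-methylhexanoate
Conditions: (COCl)2, DMF (cat.), CH2Cl2, 0 °C → rt; evaporated, used crude
Reagents that add atoms: oxalyl chloride, O=C(Cl)C(=O)Cl
Why: Acid chloride formation through the chloroiminium reagent; the low temperature avoids interchange of the ester and acid chloride termini, the one process that could erode the ee.

Step 7
Reactants: 15 methyl (3R)-3-(2-chloro-2-oxoethyl)-5-methylhexanoate; 5 1-(benzyloxy)prop-1-yne
Product: 17 methyl (3R)-3-[2-(benzyloxy)-3-methyl-4-oxocyclobut-2-en-1-yl]-5-methylhexanoate (epimers at the ring carbon), via ketene 16 (not isolated)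
Conditions: Et3N (1.3 equiv), 5 (1.5 equiv), CH2Cl2, 15 added over 4 h, 0 → 25 °C
Reagents that add atoms: none
Why: Dehydrochlorination to the aldoketene and [2+2] cycloaddition with the ynol ether; the methyl-bearing alkyne carbon is the nucleophile and bonds to the ketene carbonyl carbon, which gives the 3-alkoxy-2-methyl-4-alkylcyclobutenone regiospecifically. The new ring stereocentre is uncontrolled and is erased in step 8; the side-chain centre is not acidic.

Step 8
Reactants: 17 methyl (3R)-3-[2-(benzyloxy)-3-methyl-4-oxocyclobut-2-en-1-yl]-5-methylhexanoate; 12 (ethynyloxy)tri(propan-2-yl)silane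
Product: 22 methyl (3R)-3-[2-(benzyloxy)-6-hydroxy-3-methyl-4-(triisopropylsiloxy)phenyl]-5-methylhexanoate, via vinylketene 18 (not isolated), via alkenylcyclobutenone 19 (not isolated), via dienylketene 20 (not isolated), via cyclohexadienone 21 (not isolated)
Conditions: 12 (2 equiv), PhMe (0.3 M), argon, sealed tube, 80 °C then 110 °C
Reagents that add atoms: none
Why: Danheiser benzannulation: thermal four-electron conrotatory opening of 17 gives vinylketene 18, which undergoes regiospecific [2+2] cycloaddition with 12 to 19; a second four-electron opening gives dienylketene 20, six-electron disrotatory electrocyclisation gives dienone 21, and tautomerisation gives 22. The closest known reaction type is the thermal benzannulation of cyclobutenones with trialkylsiloxyalkynes; a 3-alkoxy-4-alkylcyclobutenone extends the substrate range, not the reaction type. Ring A closes by the pericyclic six-electron closure of 20, between the ketene carbon and the former sp3 ring carbon, after the two alkyne carbons have been joined to the carbonyl carbon and to the methyl-bearing carbon. Counted by atom map, this is two new C–C bonds plus re-formation of the bond that the first opening broke, while the original bond between the carbonyl and methyl-bearing carbons is lost. No stereocentre is created: no bond to the side-chain centre is made or broken, and the epimeric ring carbon of 17 becomes sp2, so the epimer mixture converges. The step needs regiocontrol in the ketene–alkyne union, which the polarisation of the ynol ether secures (its CH carbon attacks the ketene carbonyl carbon), so that OH, H, OSi, CH3, OBn and the side chain follow one another around the ring. It also needs outward rotation of the alkyl group in the first opening (sterically preferred), while the geometric isomers of 20 interconvert by reclosure to 19 so that only the cyclisable one is consumed. The excess of 12 is there to outrun capture of 18 by the phenol that is formed.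

Step 9
Reactants: 22 methyl (3R)-3-[2-(benzyloxy)-6-hydroxy-3-methyl-4-(triisopropylsiloxy)phenyl]-5-methylhexanoate
Product: 23 methyl (3R)-3-[2-(benzyloxy)-4,6-dihydroxy-3-methylphenyl]-5-methylhexanoate
Conditions: Bu4NF, AcOH (1:1), THF, 0 °C, argon
Reagents that add atoms: none
Why: Fluoride cleavage of the aryl silyl ether; the acetic acid buffer keeps the electron-rich phenoxide from air oxidation and from premature, base-driven lactonisation (any lactone formed converges in step 10).

Step 10
Reactants: 23 methyl (3R)-3-[2-(benzyloxy)-4,6-dihydroxy-3-methylphenyl]-5-methylhexanoate; 24 3-phenylpropanoyl chloride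
Product: 26 (4R)-5-(benzyloxy)-7-hydroxy-6-methyl-4-(2-methylpropyl)-8-(3-phenylpropanoyl)-3,4-dihydro-2H-chromen-2-one, via keto ester 25 (not isolated)
Conditions: 24 (1.1 equiv), TiCl4 (2.2 equiv), CH2Cl2, −20 → 0 °C; aqueous work-up; then p-TsOH·H2O (5 mol %), PhMe, 80 °C
Reagents that add atoms: none
Why: Friedel–Crafts acylation at the only unsubstituted ring carbon, which lies between two hydroxyls; the titanium phenoxide directs the acyl group ortho and the chelated ortho-hydroxy ketone is deactivated against further reaction. Acid then closes the six-membered lactone from the one hydroxyl that is ortho to the side chain, so a single lactone regioisomer forms.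

Step 11
Reactants: 26 (4R)-5-(benzyloxy)-7-hydroxy-6-methyl-4-(2-methylpropyl)-8-(3-phenylpropanoyl)-3,4-dihydro-2H-chromen-2-one; 27 methyl 2,2,4-trimethyl-3-oxopentanoate
Product: 29 2-[(1S)-1-[2-(benzyloxy)-4,6-dihydroxy-3-methyl-5-(3-phenylpropanoyl)phenyl]-3-methylbutyl]-3-hydroxy-4,4,6,6-tetramethylcyclohex-2-ene-1,5-dione, via triketo ester 28 (not isolated)
Conditions: 27 (3 equiv), LiN(i-Pr)2 (3 equiv), THF, −78 °C; 26 pretreated with LiN(SiMe3)2 (1.05 equiv) added, −78 → 0 °C; then LiN(SiMe3)2 (3 equiv), −78 °C → rt; cold 1 M HCl to pH 3
Reagents that add atoms: none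
Why: Claisen acylation followed by Dieckmann condensation, the sequence by which 4,4,6,6-tetramethylcyclohexane-1,3,5-triones are built from this keto ester: the enolate of 27 opens the aryl lactone (release of phenoxide makes this downhill) and the CH2 of 28 then closes ring B on the methyl ester (6-exo-trig), the acidic trione being removed as its enolate. The hydroxyl of 26 is first converted to its lithium phenoxide, which shields the neighbouring aryl ketone from enolisation; no stereocentre is formed and the existing one is not acidic.

Step 12
Reactants: 29 2-[(1S)-1-[2-(benzyloxy)-4,6-dihydroxy-3-methyl-5-(3-phenylpropanoyl)phenyl]-3-methylbutyl]-3-hydroxy-4,4,6,6-tetramethylcyclohex-2-ene-1,5-dione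
Product: 30 3-hydroxy-4,4,6,6-tetramethyl-2-[(1S)-3-methyl-1-[2,4,6-trihydroxy-3-methyl-5-(3-phenylpropanoyl)phenyl]butyl]cyclohex-2-ene-1,5-dione
Conditions: H2 (1 atm), Pd/C (10 wt %), EtOAc, rt
Reagents that add atoms: none
Why: Hydrogenolysis of the aryl benzyl ether under neutral conditions; the aryl ketone, the enolised trione and the stereocentre should be untouched, and no acid or base is present that could start cyclodehydration or retro-Michael racemisation.

## Compound list

1 | benzyl alcohol | OCc1ccccc1 | starting material
2 | trichloroethene | ClC=C(Cl)Cl | starting material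
3 | benzyl (E)-1,2-dichloroethenyl ether | Cl/C=C(/Cl)OCc1ccccc1 | intermediate
4 | lithium (benzyloxy)ethynide | [Li]C#COCc1ccccc1 | intermediate
5 | 1-(benzyloxy)prop-1-yne | CC#COCc1ccccc1 | intermediate
6 | tetrahydrofuran (oxolane) | C1CCOC1 | starting material
7 | lithium ethenolate | [Li]OC=C | intermediate
8 | (ethenyloxy)tri(propan-2-yl)silane | C=CO[Si](C(C)C)(C(C)C)C(C)C | intermediate
9 | (1,2-dibromoethoxy)tri(propan-2-yl)silane (racemic) | BrCC(Br)O[Si](C(C)C)(C(C)C)C(C)C | intermediate
10 | [(Z)-2-bromoethenyloxy]tri(propan-2-yl)silane | Br/C=C\O[Si](C(C)C)(C(C)C)C(C)C | intermediate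
11 | lithium [tri(propan-2-yl)silyloxy]ethynide | [Li]C#CO[Si](C(C)C)(C(C)C)C(C)C | intermediate
12 | (ethynyloxy)tri(propan-2-yl)silane, (triisopropylsiloxy)ethyne | C#CO[Si](C(C)C)(C(C)C)C(C)C | intermediate
13 | 3-(2-methylpropyl)glutaric anhydride, 4-(2-methylpropyl)oxane-2,6-dione | CC(C)CC1CC(=O)OC(=O)C1 | starting material
14 | (3S)-3-(2-methoxy-2-oxoethyl)-5-methylhexanoic acid | OC(=O)C[C@H](CC(C)C)CC(=O)OC | intermediate
15 | methyl (3R)-3-(2-chloro-2-oxoethyl)-5-methylhexanoate | ClC(=O)C[C@H](CC(C)C)CC(=O)OC | intermediate
16 | methyl (3R)-5-methyl-3-(2-oxoethenyl)hexanoate (ketene) | O=C=C[C@H](CC(C)C)CC(=O)OC | intermediate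
17 | methyl (3R)-3-[2-(benzyloxy)-3-methyl-4-oxocyclobut-2-en-1-yl]-5-methylhexanoate (both epimers at the ring carbon; one drawn) | O=C1C(C)=C(OCc2ccccc2)[C@@H]1[C@H](CC(C)C)CC(=O)OC | intermediate
18 | methyl (3R,4Z)-5-(benzyloxy)-6-methyl-3-(2-methylpropyl)-7-oxohepta-4,6-dienoate (vinylketene) | O=C=C(C)/C(OCc1ccccc1)=C/[C@H](CC(C)C)CC(=O)OC | intermediate
19 | methyl (3R,4Z)-5-(benzyloxy)-5-[1-methyl-2-oxo-4-(triisopropylsiloxy)cyclobut-3-en-1-yl]-3-(2-methylpropyl)pent-4-enoate (ring carbon unassigned) | O=C1C=C(O[Si](C(C)C)(C(C)C)C(C)C)C1(C)/C(OCc1ccccc1)=C/[C@H](CC(C)C)CC(=O)OC | intermediate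
20 | methyl (3R,4Z,6E)-5-(benzyloxy)-6-methyl-3-(2-methylpropyl)-9-oxo-7-(triisopropylsiloxy)nona-4,6,8-trienoate (dienylketene) | O=C=C/C(O[Si](C(C)C)(C(C)C)C(C)C)=C(C)\C(OCc1ccccc1)=C\[C@H](CC(C)C)CC(=O)OC | intermediate
21 | methyl (3R)-3-[2-(benzyloxy)-3-methyl-6-oxo-4-(triisopropylsiloxy)cyclohexa-2,4-dien-1-yl]-5-methylhexanoate (ring carbon unassigned) | O=C1C=C(O[Si](C(C)C)(C(C)C)C(C)C)C(C)=C(OCc2ccccc2)C1[C@H](CC(C)C)CC(=O)OC | intermediate
22 | methyl (3R)-3-[2-(benzyloxy)-6-hydroxy-3-methyl-4-(triisopropylsiloxy)phenyl]-5-methylhexanoate | Oc1cc(O[Si](C(C)C)(C(C)C)C(C)C)c(C)c(OCc2ccccc2)c1[C@H](CC(C)C)CC(=O)OC | intermediate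
23 | methyl (3R)-3-[2-(benzyloxy)-4,6-dihydroxy-3-methylphenyl]-5-methylhexanoate | Oc1cc(O)c(C)c(OCc2ccccc2)c1[C@H](CC(C)C)CC(=O)OC | intermediate
24 | 3-phenylpropanoyl chloride | O=C(Cl)CCc1ccccc1 | starting material
25 | methyl (3R)-3-[2-(benzyloxy)-4,6-dihydroxy-3-methyl-5-(3-phenylpropanoyl)phenyl]-5-methylhexanoate | Oc1c(C(=O)CCc2ccccc2)c(O)c(C)c(OCc2ccccc2)c1[C@H](CC(C)C)CC(=O)OC | intermediate
26 | (4R)-5-(benzyloxy)-7-hydroxy-6-methyl-4-(2-methylpropyl)-8-(3-phenylpropanoyl)-3,4-dihydro-2H-chromen-2-one | O=C1C[C@@H](CC(C)C)c2c(OCc3ccccc3)c(C)c(O)c(C(=O)CCc3ccccc3)c2O1 | intermediate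
27 | methyl 2,2,4-trimethyl-3-oxopentanoate | COC(=O)C(C)(C)C(=O)C(C)C | starting material
28 | methyl (7R)-7-[2-(benzyloxy)-4,6-dihydroxy-3-methyl-5-(3-phenylpropanoyl)phenyl]-2,2,4,4,9-pentamethyl-3,5-dioxodecanoate | COC(=O)C(C)(C)C(=O)C(C)(C)C(=O)C[C@@H](CC(C)C)c1c(OCc2ccccc2)c(C)c(O)c(C(=O)CCc2ccccc2)c1O | intermediate
29 | 2-[(1S)-1-[2-(benzyloxy)-4,6-dihydroxy-3-methyl-5-(3-phenylpropanoyl)phenyl]-3-methylbutyl]-3-hydroxy-4,4,6,6-tetramethylcyclohex-2-ene-1,5-dione | Cc1c(O)c(C(=O)CCc2ccccc2)c(O)c([C@H](CC(C)C)C2=C(O)C(C)(C)C(=O)C(C)(C)C2=O)c1OCc1ccccc1 | intermediate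
30 | 3-hydroxy-4,4,6,6-tetramethyl-2-[(1S)-3-methyl-1-[2,4,6-trihydroxy-3-methyl-5-(3-phenylpropanoyl)phenyl]butyl]cyclohex-2-ene-1,5-dione | Cc1c(O)c(C(=O)CCc2ccccc2)c(O)c([C@H](CC(C)C)C2=C(O)C(C)(C)C(=O)C(C)(C)C2=O)c1O | target

Total step count: 12. Longest linear sequence: 8 steps (13 → 30, steps 5 to 12; the line from 6 through 12 to 30 is equally long).

## Least certain steps

Step 8 (key step). The first ring opening may be too slow, because the benzyloxy group stabilises 17 as a vinylogous ester. At the temperature then required, isomerisation of 12 to the silylketene, capture of 18 by the phenol product and dimerisation of 18 would compete. Partial lactonisation of 22 in the hot mixture is harmless, since it converges in step 10. The fallback sets out from 15 and returns at 22; it makes 18 by elimination at or below room temperature, not by thermolysis. Ketene 16 (from 15 and Et3N) undergoes a Wittig reaction with prop-2-en-1-yl 2-(triphenylphosphoranylidene)propanoate to give the allenic diester F1. Amine-catalysed conjugate addition of 1 to the central allene carbon gives the 3-benzyloxy enoate F2. Zerovalent palladium (Pd(PPh3)4) and morpholine remove the allyl group to give the acid F3, and oxalyl chloride gives the acid chloride F4. Et3N then removes HCl across four atoms in the presence of 12, which gives 18 directly, and 19, 20, 21 and 22 follow on gentle warming.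

Step 11. O-acylation of the fully substituted enolate, or proton transfer from the lactone or the aryl ketone, may outrun C–C bond formation; further base would then close an enol lactone in place of ring B. The fallback sets out from 26 and returns at 30. Aqueous NaOH opens the lactone and benzyl bromide with K2CO3 benzylates both phenols and the carboxylate to give the tribenzyl ether benzyl ester F5. LiOH gives the acid F6 and oxalyl chloride the acid chloride F7. The bromomagnesium enolate of 27 (LiN(i-Pr)2, then MgBr2·OEt2) is C-acylated by F7 to the protected triketo ester F8, and LiN(SiMe3)2 closes ring B to the tribenzyl ether F9. Hydrogenolysis as in step 12 then gives 30.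

Step 10. The benzyl ether may be lost or may migrate from oxygen to carbon under the Lewis acid, and O-acylation may compete with C-acylation. The fallback sets out from 23 and returns at 25. A Hoesch reaction with 3-phenylpropanenitrile (ZnCl2, HCl gas, Et2O, 0 °C) gives the ketiminium chloride F10, which warm water hydrolyses to 25; the acid stage of step 10 then closes the lactone to 26.

Step 7. Dimerisation of the aldoketene and sigmatropic rearrangement of the benzyl ynol ether 5 may compete with the cycloaddition. The fallback sets out from 15 and returns at 17. Commercial 1-ethoxyprop-1-yne, which is thermally robust, takes the place of 5 and gives the 3-ethoxycyclobutenone F11. Acid-catalysed exchange of the vinylogous ester alkoxy group with 1 (p-TsOH, removal of ethanol) then gives 17, at the cost of one more linear step.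

Step 4. Anti elimination of silanolate (which would give bromoethyne, a hazard) may compete with loss of bromide, and the silyl group may be lost at the acetylide stage. The fallback sets out from 8 and returns at 11. Ozonolysis of 8 (O3, then PPh3) gives triisopropylsilyl formate F12, dichloromethylenation (PPh3, CCl4, THF, 60 °C) gives the 2,2-dichlorovinyl silyl ether F13, and n-BuLi (2.2 equiv) converts F13 by elimination and chlorine–lithium exchange into 11, which is quenched to 12 as in step 4.

## Further compounds

F1 | step 8 | 7-methyl 1-prop-2-en-1-yl (5R)-2-methyl-5-(2-methylpropyl)hepta-2,3-dienedioate | C=CCOC(=O)C(C)=C=C[C@H](CC(C)C)CC(=O)OC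
F2 | step 8 | 7-methyl 1-prop-2-en-1-yl (5S)-3-(benzyloxy)-2-methyl-5-(2-methylpropyl)hept-2-enedioate | C=CCOC(=O)C(C)=C(OCc1ccccc1)C[C@H](CC(C)C)CC(=O)OC
F3 | step 8 | (5S)-3-(benzyloxy)-7-methoxy-2-methyl-5-(2-methylpropyl)-7-oxohept-2-enoic acid | OC(=O)C(C)=C(OCc1ccccc1)C[C@H](CC(C)C)CC(=O)OC
F4 | step 8 | methyl (3S)-5-(benzyloxy)-7-chloro-6-methyl-3-(2-methylpropyl)-7-oxohept-5-enoate | ClC(=O)C(C)=C(OCc1ccccc1)C[C@H](CC(C)C)CC(=O)OC
F5 | step 11 | benzyl (3R)-5-methyl-3-[2,4,6-tris(benzyloxy)-3-methyl-5-(3-phenylpropanoyl)phenyl]hexanoate | O=C(OCc1ccccc1)C[C@@H](CC(C)C)c1c(OCc2ccccc2)c(C)c(OCc2ccccc2)c(C(=O)CCc2ccccc2)c1OCc1ccccc1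
F6 | step 11 | (3R)-5-methyl-3-[2,4,6-tris(benzyloxy)-3-methyl-5-(3-phenylpropanoyl)phenyl]hexanoic acid | OC(=O)C[C@@H](CC(C)C)c1c(OCc2ccccc2)c(C)c(OCc2ccccc2)c(C(=O)CCc2ccccc2)c1OCc1ccccc1
F7 | step 11 | (3R)-5-methyl-3-[2,4,6-tris(benzyloxy)-3-methyl-5-(3-phenylpropanoyl)phenyl]hexanoyl chloride | ClC(=O)C[C@@H](CC(C)C)c1c(OCc2ccccc2)c(C)c(OCc2ccccc2)c(C(=O)CCc2ccccc2)c1OCc1ccccc1
F8 | step 11 | methyl (7R)-2,2,4,4,9-pentamethyl-3,5-dioxo-7-[2,4,6-tris(benzyloxy)-3-methyl-5-(3-phenylpropanoyl)phenyl]decanoate | COC(=O)C(C)(C)C(=O)C(C)(C)C(=O)C[C@@H](CC(C)C)c1c(OCc2ccccc2)c(C)c(OCc2ccccc2)c(C(=O)CCc2ccccc2)c1OCc1ccccc1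
F9 | step 11 | 3-hydroxy-4,4,6,6-tetramethyl-2-[(1S)-3-methyl-1-[2,4,6-tris(benzyloxy)-3-methyl-5-(3-phenylpropanoyl)phenyl]butyl]cyclohex-2-ene-1,5-dione | Cc1c(OCc2ccccc2)c(C(=O)CCc2ccccc2)c(OCc2ccccc2)c([C@H](CC(C)C)C2=C(O)C(C)(C)C(=O)C(C)(C)C2=O)c1OCc1ccccc1
F10 | step 10 | methyl (3R)-3-[2-(benzyloxy)-4,6-dihydroxy-5-(1-iminio-3-phenylpropyl)-3-methylphenyl]-5-methylhexanoate chloride | Oc1c(C(=[NH2+])CCc2ccccc2)c(O)c(C)c(OCc2ccccc2)c1[C@H](CC(C)C)CC(=O)OC.[Cl-]
F11 | step 7 | methyl (3R)-3-(2-ethoxy-3-methyl-4-oxocyclobut-2-en-1-yl)-5-methylhexanoate (epimers at the ring carbon) | O=C1C(C)=C(OCC)C1[C@H](CC(C)C)CC(=O)OC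
F12 | step 4 | tri(propan-2-yl)silyl formate | O=CO[Si](C(C)C)(C(C)C)C(C)C
F13 | step 4 | (2,2-dichloroethenyloxy)tri(propan-2-yl)silane | ClC(Cl)=CO[Si](C(C)C)(C(C)C)C(C)C
A1 | alternative 1 | methyl (3S)-3-(2-hydroxy-3,3,5,5-tetramethyl-4,6-dioxocyclohex-1-en-1-yl)-5-methylhexanoate | COC(=O)C[C@H](CC(C)C)C1=C(O)C(C)(C)C(=O)C(C)(C)C1=O
A2 | alternative 1 | (4S)-5,7-dihydroxy-4-(2-methylpropyl)-3,4-dihydro-2H-chromen-2-one | O=C1C[C@H](CC(C)C)c2c(O)cc(O)cc2O1
A3 | alternative 2 | 2-[(1S)-1-[2,4-bis(benzyloxy)-6-hydroxy-5-methyl-3-(3-phenylpropanoyl)phenyl]-3-methylbutyl]-3-hydroxy-4,4,6,6-tetramethylcyclohex-2-ene-1,5-dione | Cc1c(OCc2ccccc2)c(C(=O)CCc2ccccc2)c(OCc2ccccc2)c([C@H](CC(C)C)C2=C(O)C(C)(C)C(=O)C(C)(C)C2=O)c1O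
A4 | alternative 2 | (4R)-5,7-bis(benzyloxy)-8-methyl-4-(2-methylpropyl)-6-(3-phenylpropanoyl)-3,4-dihydro-2H-chromen-2-one | O=C1C[C@@H](CC(C)C)c2c(OCc3ccccc3)c(C(=O)CCc3ccccc3)c(OCc3ccccc3)c(C)c2O1
A5 | alternative 3 | 3-hydroxy-4,4,6,6-tetramethyl-2-[(1S)-3-methyl-1-[2,4,6-tris(benzyloxy)-3-methylphenyl]butyl]cyclohex-2-ene-1,5-dione | Cc1c(OCc2ccccc2)cc(OCc2ccccc2)c([C@H](CC(C)C)C2=C(O)C(C)(C)C(=O)C(C)(C)C2=O)c1OCc1ccccc1
A6 | alternative 3 | 2,6-dimethyl-4-[(1R)-3-methyl-1-[2,4,6-tris(benzyloxy)-3-methylphenyl]butyl]heptane-3,5-dione | CC(C)C(=O)C(C(=O)C(C)C)[C@@H](CC(C)C)c1c(OCc2ccccc2)cc(OCc2ccccc2)c(C)c1OCc1ccccc1
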